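**Plan**

1. Locants: cyclohexanone ring C1' (quaternary), C2' (CHMe next to the ketone), C3' (C=O), C4', C5', C6' (CHMe); side chain C1 (ArCH2), C2=C3(Me), C4 (CHOH), C5 (CH2 on C1').
2. Cuts: C3–C4 (alkenyl metal + aldehyde), aryl–C1 (aryllithium + propargylic bromide), C4=C5 (one-carbon Wittig), and in the ring C1'–C2' and C5'–C6' by a retro-Diels–Alder, after moving the C3' oxygen onto a C3'=C4' alkene and raising C5 to a formyl group.
3. Enabling feature: C1' carries the chain CH2 (C5, a latent CHO) between C2'-H(Me) (methyl trans to C1'-Me) and C6'-H(Me) (methyl cis). This is the endo adduct of (E)-penta-1,3-diene and (E)-2-methylbut-2-enal. C3' lies three atoms from C5, so a C5 carboxyl can deliver the ketone oxygen through a γ-lactone.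
4. Forward order: the Diels–Alder closes the only ring that is built; iodolactonisation, deiodination, lactol formation, methylenation, hydroboration and double oxidation give the keto-aldehyde; orcinol gives the aryl butyne; an alkenylzinc addition joins the two; desilylation and phenol-to-quinone oxidation finish.
5. Stereochemistry: C1', C2', C6' from the suprafacial endo cycloaddition (absolute sense from a chiral oxazaborolidinium Lewis acid); C4 from the (+)-MIB-catalysed alkenylzinc addition; the (E)-alkene from syn-hydrozirconation; the epimerisable C2' centre meets no strong base once C3' is a ketone.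

Key step: step 1

Assumption (chemistry): the (S)-oxazaborolidinium catalyst is taken to expose the enal face that leads to 3; if the facial sense for this enal is the opposite one, the (R)-catalyst is used and nothing else changes.

**Route**

Step 1
Reactants: 1 (E)-penta-1,3-diene; 2 (E)-2-methylbut-2-enal
Product: 3 (1S,2R,6R)-1,2,6-trimethylcyclohex-3-ene-1-carbaldehyde
Conditions: (S)-1-(2-methylphenyl)-3,3-diphenyltetrahydro-1H,3H-pyrrolo[1,2-c][1,3,2]oxazaborole (10 mol %), AlBr3 (8 mol %), CH2Cl2, −40 → −20 °C, excess 1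
Reagents that add atoms: none
Why: Coordination of the formyl oxygen of 2 to the cationic boron lowers the enal LUMO and a concerted, asynchronous, suprafacial [4+2] cycloaddition (Diels–Alder) follows; the closest known type is the chiral oxazaborolidinium-catalysed Diels–Alder reaction of α-methyl enals with acyclic dienes. The cyclohexene ring (C1'–C6') closes by two-bond [4+2] annulation, C5'–C6' bonding running ahead of C1'–C2'. C1' and C6' take their cis methyls from the (E)-geometry of 2 (stereospecific); C2' follows from the endo approach of the coordinated formyl group, which puts both enal methyls exo and leaves C2'-Me cis to CHO and trans to C1'-Me; the absolute configuration of all three comes from the catalyst, which shields one face of the s-trans enal. The step needs "ortho" regioselectivity (methyl-bearing diene terminus to the formyl-bearing carbon), secured by pairing of the unsubstituted diene terminus with the enal β-carbon, and endo selectivity, secured by secondary orbital overlap and the exo placement of the two methyls; only the (E)-diene reaches the s-cis form, so traces of (Z)-diene stay behind.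

Step 2
Reactants: 3 (1S,2R,6R)-1,2,6-trimethylcyclohex-3-ene-1-carbaldehyde
Product: 4 (1S,2R,6R)-1,2,6-trimethylcyclohex-3-ene-1-carboxylic acid
Conditions: NaClO2, NaH2PO4, 2-methylbut-2-ene, t-BuOH/H2O, 0 °C → rt
Reagents that add atoms: sodium chlorite, [Na+].[O-]Cl=O
Why: Chlorite (Pinnick) oxidation should convert the hindered α-quaternary aldehyde into the acid without touching the ring alkene, the hypochlorite being trapped by the added alkene, and no stereocentre is involved.

Step 3
Reactants: 4 (1S,2R,6R)-1,2,6-trimethylcyclohex-3-ene-1-carboxylic acid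
Product: 5 4-iodo-1,2,8-trimethyl-6-oxabicyclo[3.2.1]octan-7-one (γ-lactone from the C5 carboxyl to C3', oxygen cis to C5, iodine at C4' trans to that oxygen, methyls as in 4)
Conditions: I2, NaHCO3, MeCN/H2O, 0 °C → rt, dark
Reagents that add atoms: iodine, II
Why: Iodolactonisation: the carboxylate opens the iodonium ion in a 5-exo, anti fashion, which is only possible at C3' on the ring face that bears the carboxyl, so the oxygen is placed regiospecifically on the future ketone carbon.

Step 4
Reactants: 5 4-iodo-1,2,8-trimethyl-6-oxabicyclo[3.2.1]octan-7-one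
Product: 6 1,2,8-trimethyl-6-oxabicyclo[3.2.1]octan-7-one (γ-lactone C5(=O)–O–C3', C4' now CH2)
Conditions: Bu3SnH, AIBN (cat.), PhH, 80 °C
Reagents that add atoms: none
Why: Radical-chain dehalogenation should remove the iodine from C4' and leave the lactone and the three methyl-bearing stereocentres untouched.

Step 5
Reactants: 6 1,2,8-trimethyl-6-oxabicyclo[3.2.1]octan-7-one
Product: 7 1,2,8-trimethyl-6-oxabicyclo[3.2.1]octan-7-ol (lactol, both anomers)
Conditions: i-Bu2AlH, CH2Cl2, −78 °C; aqueous sodium potassium tartrate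
Reagents that add atoms: none
Why: Partial reduction of a γ-lactone with i-Bu2AlH at low temperature should stop at the lactol because the aluminium hemiacetal does not collapse at −78 °C.

Step 6
Reactants: 7 1,2,8-trimethyl-6-oxabicyclo[3.2.1]octan-7-ol
Product: 8 (1R,2S,3S,4R)-3-ethenyl-2,3,4-trimethylcyclohexan-1-ol
Conditions: Ph3PCH3Br, t-BuOK (3 equiv each), THF, 0 → 45 °C
Reagents that add atoms: methyltriphenylphosphonium bromide, C[P+](c1ccccc1)(c1ccccc1)c1ccccc1.[Br-]
Why: Wittig methylenation of the ring-opened hydroxy-aldehyde form of the lactol should turn C5 into a vinyl group (C5=C4) and free the C3' hydroxyl, the excess ylide covering the alkoxide that forms.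

Step 7
Reactants: 8 (1R,2S,3S,4R)-3-ethenyl-2,3,4-trimethylcyclohexan-1-ol
Product: 10 (1R,2S,3S,4R)-3-(2-hydroxyethyl)-2,3,4-trimethylcyclohexan-1-ol, via bis-9-BBN adduct 9 (not isolated)
Conditions: 9-BBN-H (2.5 equiv), THF, 0 °C → rt; then NaOH (aq), H2O2, 0 °C → rt
Reagents that add atoms: hydrogen peroxide, OO
Why: Anti-Markovnikov hydroboration of the terminal vinyl group followed by alkaline peroxide oxidation should give the primary alcohol at C4, and the base is used here before any enolisable ketone exists.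

Step 8
Reactants: 10 (1R,2S,3S,4R)-3-(2-hydroxyethyl)-2,3,4-trimethylcyclohexan-1-ol
Product: 11 2-[(1S,2S,6R)-1,2,6-trimethyl-3-oxocyclohexyl]acetaldehyde
Conditions: (COCl)2, DMSO, CH2Cl2, −78 °C; i-Pr2NEt, −78 → −30 °C; pH 7 buffer
Reagents that add atoms: none
Why: Swern oxidation activates both hydroxyls before the base is added, so no lactol can form and be over-oxidised to a δ-lactone, and the hindered amine at low temperature should leave the new α-stereocentre C2' unchanged.

Step 9
Reactants: 12 5-methylbenzene-1,3-diol (orcinol)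
Product: 13 1,3-bis(methoxymethoxy)-5-methylbenzene
Conditions: MOMCl, i-Pr2NEt, CH2Cl2, 0 °C → rt
Reagents that add atoms: chloromethyl methyl ether, COCCl
Why: O-Alkylation of both phenols (MOM protection) installs the two acetal groups that direct the ortho-metalation of the next step.

Step 10
Reactants: 13 1,3-bis(methoxymethoxy)-5-methylbenzene; 14 1-bromobut-2-yne
Product: 16 2-(but-2-yn-1-yl)-1,3-bis(methoxymethoxy)-5-methylbenzene, via aryllithium 15 (not isolated)
Conditions: n-BuLi, THF, 0 °C; CuBr·SMe2 (10 mol %), then 14, −40 → 0 °C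
Reagents that add atoms: none
Why: Directed ortho-metalation takes place between the two MOM ethers, and the copper-assisted substitution of the primary propargylic bromide at its CH2 terminus (SN2) should give the aryl butyne.

Step 11
Reactants: 16 2-(but-2-yn-1-yl)-1,3-bis(methoxymethoxy)-5-methylbenzene
Product: 17 2-(but-2-yn-1-yl)-5-methylbenzene-1,3-diol
Conditions: HCl (3 M aq), MeOH, rt
Reagents that add atoms: none
Why: Acid-catalysed acetal exchange with methanol removes both MOM groups at a stage where nothing acid-sensitive is present, because the aryl MOM ethers could not be cleaved safely next to the later allylic alcohol.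

Step 12
Reactants: 17 2-(but-2-yn-1-yl)-5-methylbenzene-1,3-diol
Product: 18 2-(but-2-yn-1-yl)-4-chloro-5-methylbenzene-1,3-diol
Conditions: NCS (1.0 equiv), MeCN, 0 °C
Reagents that add atoms: N-chlorosuccinimide, O=C1CCC(=O)N1Cl
Why: Electrophilic aromatic chlorination: the two free ring positions are equivalent by symmetry and each is ortho/para to a hydroxyl, so one equivalent should give a single monochloride.

Step 13
Reactants: 18 2-(but-2-yn-1-yl)-4-chloro-5-methylbenzene-1,3-diol
Product: 19 [2-(but-2-yn-1-yl)-4-chloro-5-methyl-1,3-phenylene]bis(oxy)bis[tert-butyl(dimethyl)silane]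
Conditions: TBSCl, imidazole, DMF, rt → 40 °C
Reagents that add atoms: tert-butyl(chloro)dimethylsilane, CC(C)(C)[Si](C)(C)Cl
Why: Silylation of both phenols gives ethers that should survive the organometallic step and come off with buffered fluoride under near-neutral conditions.

Step 14
Reactants: 19 [2-(but-2-yn-1-yl)-4-chloro-5-methyl-1,3-phenylene]bis(oxy)bis[tert-butyl(dimethyl)silane]; 11 2-[(1S,2S,6R)-1,2,6-trimethyl-3-oxocyclohexyl]acetaldehyde
Product: 22 (2S,3S,4R)-3-[(2S,3E)-5-{2,6-bis[(tert-butyldimethylsilyl)oxy]-3-chloro-4-methylphenyl}-2-hydroxy-3-methylpent-3-en-1-yl]-2,3,4-trimethylcyclohexan-1-one, via alkenylzirconocene chloride 20 (not isolated), via alkenylmethylzinc 21 (not isolated)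
Conditions: Cp2Zr(H)Cl (1.3 equiv), CH2Cl2, rt; Me2Zn (PhMe), −65 °C; (+)-3-exo-morpholinoisoborneol ((+)-MIB, 10 mol %), then 11, −30 → 0 °C; NH4Cl (aq)
Reagents that add atoms: none
Why: Syn-hydrozirconation places zirconium on the less hindered, methyl-bearing alkyne carbon and fixes the (E)-alkene, and after Zr→Zn transmetalation the amino-alcohol-catalysed alkenylzinc addition attacks the Re face of the aldehyde (S at C4, catalyst control) while the alkenylzinc is inert to the hindered ring ketone.

Step 15
Reactants: 22 bis-TBS ether (name as in step 14)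
Product: 23 4-chloro-2-{(2E,4S)-4-hydroxy-3-methyl-5-[(1S,2S,6R)-1,2,6-trimethyl-3-oxocyclohexyl]pent-2-en-1-yl}-5-methylbenzene-1,3-diol
Conditions: Bu4NF, AcOH (1:1), THF, 0 °C
Reagents that add atoms: none
Why: Fluoride cleaves the two aryl silyl ethers, and the acetic acid buffer keeps the phenoxides and the epimerisable C2' centre away from basic conditions.

Step 16
Reactants: 23 resorcinol (name as in step 15)
Product: 24 2-chloro-5-hydroxy-6-{(2E,4S)-4-hydroxy-3-methyl-5-[(1S,2S,6R)-1,2,6-trimethyl-3-oxocyclohexyl]pent-2-en-1-yl}-3-methylcyclohexa-2,5-diene-1,4-dione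
Conditions: (KO3S)2NO (2.2 equiv), KH2PO4 buffer, H2O/acetone, 0 °C → rt
Reagents that add atoms: potassium nitrosodisulfonate, [K+].[K+].[O]N(S(=O)(=O)[O-])S(=O)(=O)[O-]
Why: Teuber oxidation: the nitroxyl radical oxidises the phenol whose para position is the only aryl CH to the para-quinone, which leaves the second hydroxyl as the 2-hydroxy group of the quinone, and the buffered medium should spare the allylic alcohol and C2'.

**Compound list**

1 | (E)-penta-1,3-diene | C=C/C=C/C | starting material
2 | (E)-2-methylbut-2-enal | C/C=C(\C)C=O | starting material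
3 | (1S,2R,6R)-1,2,6-trimethylcyclohex-3-ene-1-carbaldehyde | O=C[C@@]1(C)[C@H](C)CC=C[C@H]1C | intermediate
4 | (1S,2R,6R)-1,2,6-trimethylcyclohex-3-ene-1-carboxylic acid | OC(=O)[C@@]1(C)[C@H](C)CC=C[C@H]1C | intermediate
5 | 4-iodo-1,2,8-trimethyl-6-oxabicyclo[3.2.1]octan-7-one (O cis to the carbonyl bridge carbon, I trans to O) | O=C1O[C@@H]2[C@@H](I)C[C@@H](C)[C@@]1(C)[C@@H]2C | intermediate
6 | 1,2,8-trimethyl-6-oxabicyclo[3.2.1]octan-7-one | O=C1O[C@@H]2CC[C@@H](C)[C@@]1(C)[C@@H]2C | intermediate
7 | 1,2,8-trimethyl-6-oxabicyclo[3.2.1]octan-7-ol (anomer mixture) | OC1O[C@@H]2CC[C@@H](C)[C@@]1(C)[C@@H]2C | intermediate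
8 | (1R,2S,3S,4R)-3-ethenyl-2,3,4-trimethylcyclohexan-1-ol | C=C[C@@]1(C)[C@H](C)CC[C@@H](O)[C@H]1C | intermediate
9 | bis-9-BBN adduct of 8 (C4–B and C3'–O–B, each boron in a 9-borabicyclo[3.3.1]nonane) | C1CCC2CCCC1B2CC[C@@]3(C)[C@H](C)CC[C@@H](OB4C5CCCC4CCC5)[C@H]3C | intermediate
10 | (1R,2S,3S,4R)-3-(2-hydroxyethyl)-2,3,4-trimethylcyclohexan-1-ol | OCC[C@@]1(C)[C@H](C)CC[C@@H](O)[C@H]1C | intermediate
11 | 2-[(1S,2S,6R)-1,2,6-trimethyl-3-oxocyclohexyl]acetaldehyde | O=CC[C@@]1(C)[C@H](C)CCC(=O)[C@H]1C | intermediate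
12 | 5-methylbenzene-1,3-diol | Cc1cc(O)cc(O)c1 | starting material
13 | 1,3-bis(methoxymethoxy)-5-methylbenzene | COCOc1cc(C)cc(OCOC)c1 | intermediate
14 | 1-bromobut-2-yne | CC#CCBr | starting material
15 | [2,6-bis(methoxymethoxy)-4-methylphenyl]lithium | [Li]c1c(OCOC)cc(C)cc1OCOC | intermediate
16 | 2-(but-2-yn-1-yl)-1,3-bis(methoxymethoxy)-5-methylbenzene | CC#CCc1c(OCOC)cc(C)cc1OCOC | intermediate
17 | 2-(but-2-yn-1-yl)-5-methylbenzene-1,3-diol | CC#CCc1c(O)cc(C)cc1O | intermediate
18 | 2-(but-2-yn-1-yl)-4-chloro-5-methylbenzene-1,3-diol | CC#CCc1c(O)cc(C)c(Cl)c1O | intermediate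
19 | [2-(but-2-yn-1-yl)-4-chloro-5-methyl-1,3-phenylene]bis(oxy)bis[tert-butyl(dimethyl)silane] | CC#CCc1c(O[Si](C)(C)C(C)(C)C)cc(C)c(Cl)c1O[Si](C)(C)C(C)(C)C | intermediate
20 | chlorobis(cyclopentadienyl)[(E)-4-aryl-but-2-en-2-yl]zirconium (aryl as in 19) | C/C(=C\Cc1c(O[Si](C)(C)C(C)(C)C)cc(C)c(Cl)c1O[Si](C)(C)C(C)(C)C)[Zr](Cl)(C1C=CC=C1)C1C=CC=C1 | intermediate
21 | [(E)-4-aryl-but-2-en-2-yl](methyl)zinc (aryl as in 19) | C/C(=C\Cc1c(O[Si](C)(C)C(C)(C)C)cc(C)c(Cl)c1O[Si](C)(C)C(C)(C)C)[Zn]C | intermediate
22 | (2S,3S,4R)-3-[(2S,3E)-5-{2,6-bis[(tert-butyldimethylsilyl)oxy]-3-chloro-4-methylphenyl}-2-hydroxy-3-methylpent-3-en-1-yl]-2,3,4-trimethylcyclohexan-1-one | Cc1cc(O[Si](C)(C)C(C)(C)C)c(C/C=C(\C)[C@@H](O)C[C@@]2(C)[C@H](C)CCC(=O)[C@H]2C)c(O[Si](C)(C)C(C)(C)C)c1Cl | intermediate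
23 | 4-chloro-2-{(2E,4S)-4-hydroxy-3-methyl-5-[(1S,2S,6R)-1,2,6-trimethyl-3-oxocyclohexyl]pent-2-en-1-yl}-5-methylbenzene-1,3-diol | Cc1cc(O)c(C/C=C(\C)[C@@H](O)C[C@@]2(C)[C@H](C)CCC(=O)[C@H]2C)c(O)c1Cl | intermediate
24 | 2-chloro-5-hydroxy-6-{(2E,4S)-4-hydroxy-3-methyl-5-[(1S,2S,6R)-1,2,6-trimethyl-3-oxocyclohexyl]pent-2-en-1-yl}-3-methylcyclohexa-2,5-diene-1,4-dione | CC1=C(Cl)C(=O)C(C/C=C(\C)[C@@H](O)C[C@@]2(C)[C@H](C)CCC(=O)[C@H]2C)=C(O)C1=O | target

**Count**

Total steps: 16. Longest linear sequence: 11 steps (steps 1–8, then 14–16).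

**Steps most likely to fail**

Step 1. The trisubstituted enal may add too slowly to an unactivated diene, and the chiral Lewis acid may give insufficient facial or endo selection. The fallback sets out from 1 and 2 and returns at 4. The cycloaddition is run with Me2AlCl in CH2Cl2 at −20 °C, which should also favour the endo adduct but gives it as the racemate, that is 3 together with its enantiomer (1R,2S,6S)-1,2,6-trimethylcyclohex-3-ene-1-carbaldehyde F1. Chlorite oxidation as in step 2 gives acid 4 mixed with (1R,2S,6S)-1,2,6-trimethylcyclohex-3-ene-1-carboxylic acid F2. The acids are resolved by fractional crystallisation with 1-phenylethylamine, used as whichever enantiomer forms the less soluble salt with 4; the salt 1-phenylethan-1-aminium (1S,2R,6R)-1,2,6-trimethylcyclohex-3-ene-1-carboxylate F3 is collected and split with dilute HCl to return 4.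

Step 14. Regiocontrol in the hydrozirconation of the internal alkyne may be incomplete, the facial selectivity of the alkenylzinc addition to a β-quaternary aliphatic aldehyde may be low, and the keto-aldehyde may undergo intramolecular aldol addition. The fallback sets out from 19 and 11 and returns at 22. Hydrozirconation of 19 with Cp2Zr(H)Cl and iodinolysis (I2) gives {4-chloro-2-[(2E)-3-iodobut-2-en-1-yl]-5-methyl-1,3-phenylene}bis(oxy)bis[tert-butyl(dimethyl)silane] F4, which can be purified from any regioisomer. Nozaki–Hiyama–Kishi coupling of F4 with 11 (CrCl2, NiCl2 cat., DMF) is selective for the aldehyde and gives the allylic alcohol as both C4 epimers F5. MnO2 oxidises only the allylic alcohol to the enone F6. Reduction with (R)-2-methyl-CBS-oxazaborolidine and catecholborane at −78 °C, in which the conjugated enone should react ahead of the flanked ring ketone, gives 22.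

Step 3. Lactonisation may be slow because the iodonium ion must form on the ring face that carries the axial C6' methyl (1,3-diaxial clash with iodine), which would allow iodohydrin formation to compete. The fallback sets out from 4 and returns at 6. Acid 4 is cyclised directly by proton-initiated Markovnikov hydro-acyloxylation of the ring alkene (AgOTf, 5 mol %, ClCH2CH2Cl, 70 °C), in which only a hydrogen enters at C4'; no new compound arises (F0), and steps 3 and 4 are both replaced.

**Further compounds**

F1 | step 1 | (1R,2S,6S)-1,2,6-trimethylcyclohex-3-ene-1-carbaldehyde | O=C[C@]1(C)[C@@H](C)CC=C[C@@H]1C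
F2 | step 1 | (1R,2S,6S)-1,2,6-trimethylcyclohex-3-ene-1-carboxylic acid | OC(=O)[C@]1(C)[C@@H](C)CC=C[C@@H]1C
F3 | step 1 | 1-phenylethan-1-aminium (1S,2R,6R)-1,2,6-trimethylcyclohex-3-ene-1-carboxylate (one enantiomer of the amine, its stereocentre left unspecified in the SMILES) | [O-]C(=O)[C@@]1(C)[C@H](C)CC=C[C@H]1C.CC([NH3+])c1ccccc1
F0 | step 3 | none | none
F4 | step 14 | {4-chloro-2-[(2E)-3-iodobut-2-en-1-yl]-5-methyl-1,3-phenylene}bis(oxy)bis[tert-butyl(dimethyl)silane] | C/C(I)=C\Cc1c(O[Si](C)(C)C(C)(C)C)cc(C)c(Cl)c1O[Si](C)(C)C(C)(C)C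
F5 | step 14 | (2S,3S,4R)-3-[(3E)-5-{2,6-bis[(tert-butyldimethylsilyl)oxy]-3-chloro-4-methylphenyl}-2-hydroxy-3-methylpent-3-en-1-yl]-2,3,4-trimethylcyclohexan-1-one, both epimers at the carbinol carbon | Cc1cc(O[Si](C)(C)C(C)(C)C)c(C/C=C(\C)C(O)C[C@@]2(C)[C@H](C)CCC(=O)[C@H]2C)c(O[Si](C)(C)C(C)(C)C)c1Cl
F6 | step 14 | (2S,3S,4R)-3-[(3E)-5-{2,6-bis[(tert-butyldimethylsilyl)oxy]-3-chloro-4-methylphenyl}-3-methyl-2-oxopent-3-en-1-yl]-2,3,4-trimethylcyclohexan-1-one | Cc1cc(O[Si](C)(C)C(C)(C)C)c(C/C=C(\C)C(=O)C[C@@]2(C)[C@H](C)CCC(=O)[C@H]2C)c(O[Si](C)(C)C(C)(C)C)c1Cl
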